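**Retrosynthetic overview**
- Germacranolide numbering is used: carbocycle C1–C10, ketone C2, lactone C12(=O)–O6–C6, ester carbinol C8, C13 = CH2OAc. The C8 methacrylate and C13 acetate go on last; before that C13 is an S-ethyl thioester and O8 a TBS ether.
- Key disconnection: C6–C7 and C11–C12 are cut together. This opens the ten-membered ring and the butenolide to the acyclic trienone 13, which carries an alkynyl thioester (C7≡C11–C13) and an enol carbonate on O6. Forward, one SmI2 cascade closes the carbocycle first (C6–C7) and the lactone second (C11–C12).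
- Enabling feature: C6 is the δ-carbon of the C2 ketone through C3=C4–C5=C6, so the target's C2(=O)–C3H2–C4(Me)=C5H–C6 unit is the α-protonated form of a C2 dienolate. O6 bridges C6 and C12, and C11 is α to the C13 carbonyl. One reductive δ-coupling plus acyl transfer therefore builds ring C1–C10 and ring O6–C12–C11=C7–C6.
- 13 comes from a Nozaki–Hiyama–Kishi union (C1–C2) of vinyl iodide 7 with dienal 11, then oxidation.
- 7 comes from 3-(trimethylsilyl)propynal (asymmetric propargylation sets C8, the only reagent-controlled centre); 11 comes from 4-methylpyridine by ring opening to the symmetrical C2–C6 dialdehyde enolate.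

Key step: step 11

Remark: the C3=C4 and C5=C6 double bonds of 11–13 are drawn E,E; their geometry is of no consequence because both are reorganised in step 11.

**Step 1**
Reactants: 1 3-(trimethylsilyl)prop-2-ynal; 2 allenylboronic acid pinacol ester
Product: 3 (S)-1-(trimethylsilyl)hexa-1,5-diyn-3-ol
Conditions: (S)-TRIP [(S)-3,3'-bis(2,4,6-triisopropylphenyl)-1,1'-binaphthyl-2,2'-diyl hydrogen phosphate] (5 mol%), 4 Å MS, toluene, −20 °C; aq. NaHCO3 work-up
Reagents that add atoms: none
Why: Chiral-phosphoric-acid-catalysed allenylboration (propargylation) of the aldehyde through a chair transition state should give the homopropargylic alcohol, and the catalyst antipode is chosen so that C8 is S (the other antipode is used if the sense is reversed for an ynal).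

**Step 2**
Reactants: 3 (S)-1-(trimethylsilyl)hexa-1,5-diyn-3-ol
Product: 4 (S)-3-(tert-butyldimethylsilyloxy)-1-(trimethylsilyl)hexa-1,5-diyne
Conditions: TBSCl, imidazole, DMF, rt
Reagents that add atoms: tert-butyldimethylsilyl chloride CC(C)(C)[Si](C)(C)Cl
Why: Standard silylation of a secondary propargylic alcohol; the stereocentre is untouched.

**Step 3**
Reactants: 4 (S)-3-(tert-butyldimethylsilyloxy)-1-(trimethylsilyl)hexa-1,5-diyne
Product: 5 (S,E)-3-(tert-butyldimethylsilyloxy)-6-iodo-5-methyl-1-(trimethylsilyl)hex-5-en-1-yne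
Conditions: AlMe3 (2.5 equiv), Cp2ZrCl2 (20 mol%), CH2Cl2, 0 °C to rt; then I2, THF, −30 °C
Reagents that add atoms: trimethylaluminium C[Al](C)C; iodine II
Why: Negishi zirconium-catalysed methylalumination adds Me and Al syn across the terminal alkyne (the silyl-capped internal alkyne reacts much more slowly), and iodinolysis with retention should give the E trisubstituted vinyl iodide.

**Step 4**
Reactants: 5 (S,E)-3-(tert-butyldimethylsilyloxy)-6-iodo-5-methyl-1-(trimethylsilyl)hex-5-en-1-yne
Product: 6 (S,E)-3-(tert-butyldimethylsilyloxy)-6-iodo-5-methylhex-5-en-1-yne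
Conditions: K2CO3 (0.2 equiv), MeOH, rt
Reagents that add atoms: none
Why: Methanolysis of the alkynyl C–Si bond (protodesilylation) leaves the TBS ether and the vinyl iodide intact.

**Step 5**
Reactants: 6 (S,E)-3-(tert-butyldimethylsilyloxy)-6-iodo-5-methylhex-5-en-1-yne
Product: 7 S-ethyl (S,E)-4-(tert-butyldimethylsilyloxy)-7-iodo-6-methylhept-6-en-2-ynethioate
Conditions: LDA (1.05 equiv), THF, −78 °C; then inverse addition to EtSC(O)Cl, −78 °C
Reagents that add atoms: S-ethyl chlorothioformate CCSC(=O)Cl
Why: Acylation of the lithium acetylide with a chlorothioformate gives the alkynyl thioester; LDA at −78 °C does not touch the vinyl iodide.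

**Step 6**
Reactants: 8 4-methylpyridine
Product: 9 4-methylpyridinium-1-sulfonate
Conditions: ClSO3H (0.5 equiv), CHCl3, 0 °C
Reagents that add atoms: chlorosulfonic acid OS(=O)(=O)Cl
Why: N-sulfonation of the pyridine gives the sulfur trioxide adduct, which precipitates; the second equivalent of 8 takes up the HCl.

**Step 7**
Reactants: 9 4-methylpyridinium-1-sulfonate
Product: 10 potassium (1E,3E)-3-methyl-5-oxopenta-1,3-dien-1-olate
Conditions: aq. KOH (4 equiv), −20 °C, then 60 °C; crystallisation
Reagents that add atoms: potassium hydroxide [K+].[OH-]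
Why: Zincke-type alkaline ring opening of an N-sulfonylpyridinium (the glutaconaldehyde synthesis) should give the C2-symmetrical 3-methylglutaconaldehyde enolate, which is the C2–C6 unit with its methyl group.

**Step 8**
Reactants: 10 potassium (1E,3E)-3-methyl-5-oxopenta-1,3-dien-1-olate
Product: 11 (1E,3E)-3-methyl-5-oxopenta-1,3-dien-1-yl methyl carbonate
Conditions: ClCO2Me (1.1 equiv), MeCN, 0 °C
Reagents that add atoms: methyl chloroformate COC(=O)Cl
Why: O-acylation of the ambident vinylogous carboxylate by the hard chloroformate; because the enolate is symmetrical, only one O-acyl dienal can form, and this puts the future lactone carbonyl C12 on O6.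

**Step 9**
Reactants: 7 S-ethyl (S,E)-4-(tert-butyldimethylsilyloxy)-7-iodo-6-methylhept-6-en-2-ynethioate; 11 (1E,3E)-3-methyl-5-oxopenta-1,3-dien-1-yl methyl carbonate
Product: 12 S-ethyl (4S,6E,9E,11E)-4-(tert-butyldimethylsilyloxy)-8-hydroxy-12-(methoxycarbonyloxy)-6,10-dimethyldodeca-6,9,11-trien-2-ynethioate (both epimers at the new carbinol)
Conditions: CrCl2 (4 equiv), NiCl2 (2 mol%), anhydrous DMSO/THF, rt
Reagents that add atoms: none
Why: Nozaki–Hiyama–Kishi reaction: the alkenylchromium formed from the vinyl iodide adds 1,2 to the aldehyde with retention of the E geometry and should leave the thioester, alkyne and carbonate alone; the new carbinol centre is removed in step 10.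

**Step 10**
Reactants: 12 S-ethyl (4S,6E,9E,11E)-4-(tert-butyldimethylsilyloxy)-8-hydroxy-12-(methoxycarbonyloxy)-6,10-dimethyldodeca-6,9,11-trien-2-ynethioate
Product: 13 S-ethyl (4S,6E,9E,11E)-4-(tert-butyldimethylsilyloxy)-12-(methoxycarbonyloxy)-6,10-dimethyl-8-oxododeca-6,9,11-trien-2-ynethioate
Conditions: Dess–Martin periodinane, NaHCO3, CH2Cl2, 0 °C
Reagents that add atoms: none
Why: Dess–Martin oxidation of the doubly allylic alcohol gives the cross-conjugated trienone under neutral conditions.

**Step 11**
Reactants: 13 S-ethyl (4S,6E,9E,11E)-4-(tert-butyldimethylsilyloxy)-12-(methoxycarbonyloxy)-6,10-dimethyl-8-oxododeca-6,9,11-trien-2-ynethioate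
Product: 17 S-ethyl (6R,8S)-8-(tert-butyldimethylsilyloxy)-2-oxogermacra-1(10)E,4E,7(11)-trien-12,6-olide-13-thioate, via samarium dienolate radical 14 (not isolated), via cyclised samarium dienolate–allenolate 15 (not isolated), via lactone samarium dienolate 16 (not isolated)
Conditions: SmI2 (2.1 equiv), HMPA (8 equiv), THF, −78 °C, simultaneous slow addition of 13 and SmI2 (about 1 mM); then AcOH in THF, −78 °C
Reagents that add atoms: none
Why: Proposed new method: one electron from SmI2 turns the trienone into a samarium dienolate whose spin sits on the terminal δ-carbon C6 (an α-carbonate allyl radical, 14), which should add to C7 of the alkynyl thioester in a 10-exo-dig closure of the carbocycle; a second electron converts the α-acyl vinyl radical into the samarium allenolate 15, whose C11 attacks the carbonate on O6 in a 5-exo-trig Dieckmann-type acyl transfer with loss of methoxide (butenolide, 16), and acetic acid then protonates the C2 dienolate at C3 so that C4=C5 stays out of conjugation. The closest known reaction types are SmI2-mediated reductive β,β-couplings of enones with alkynoates and acrylates (ketyl–olefin type), SmI2 closures of medium rings, and Dieckmann or Reformatsky acylations of samarium enolates; new are the vinylogous δ site of coupling, the carbonate as internal acyl donor and the ten-membered ring. C6 is set in the radical addition: the C8 silyloxy group is expected to lie anti to the forming bond (Felkin–Anh-type), the tether puts C5 and C9 on the same face, and trivalent samarium bridging the carbonate and thioester carbonyls holds O6 syn to C11, which together should give 6R from 8S. The C4=C5 alkene should emerge E from the W-shaped dienolate. The step needs δ- over β-coupling (C6 is the unhindered terminus, C4 and C10 are fully substituted), ring closure over dimerisation (slow addition at high dilution), C- over O-acylation (five-membered transition state) and α- over γ-protonation (kinetic quench at −78 °C).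

**Step 12**
Reactants: 17 S-ethyl (6R,8S)-8-(tert-butyldimethylsilyloxy)-2-oxogermacra-1(10)E,4E,7(11)-trien-12,6-olide-13-thioate
Product: 18 (6R,8S)-8-(tert-butyldimethylsilyloxy)-2,13-dioxogermacra-1(10)E,4E,7(11)-trien-12,6-olide (13-aldehyde)
Conditions: Et3SiH (3 equiv), Pd/C (10% palladium on carbon, 10 mol%), acetone, rt
Reagents that add atoms: none
Why: Fukuyama reduction converts the thioester into the aldehyde and is selective over the lactone and the ketone.

**Step 13**
Reactants: 18 (6R,8S)-8-(tert-butyldimethylsilyloxy)-2,13-dioxogermacra-1(10)E,4E,7(11)-trien-12,6-olide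
Product: 19 (6R,8S)-8-(tert-butyldimethylsilyloxy)-13-hydroxy-2-oxogermacra-1(10)E,4E,7(11)-trien-12,6-olide
Conditions: NaBH4 (0.3 equiv), MeOH/CH2Cl2 (1:1), −78 °C
Reagents that add atoms: none
Why: At −78 °C borohydride should reduce the aldehyde 1,2 much faster than the hindered ring enone, the lactone or the tetrasubstituted C7=C11 alkene.

**Step 14**
Reactants: 19 (6R,8S)-8-(tert-butyldimethylsilyloxy)-13-hydroxy-2-oxogermacra-1(10)E,4E,7(11)-trien-12,6-olide
Product: 20 (6R,8S)-13-acetoxy-8-(tert-butyldimethylsilyloxy)-2-oxogermacra-1(10)E,4E,7(11)-trien-12,6-olide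
Conditions: Ac2O, pyridine, DMAP (5 mol%), CH2Cl2, 0 °C
Reagents that add atoms: acetic anhydride CC(=O)OC(C)=O
Why: Routine acetylation of the primary allylic alcohol.

**Step 15**
Reactants: 20 (6R,8S)-13-acetoxy-8-(tert-butyldimethylsilyloxy)-2-oxogermacra-1(10)E,4E,7(11)-trien-12,6-olide
Product: 21 (6R,8S)-13-acetoxy-8-hydroxy-2-oxogermacra-1(10)E,4E,7(11)-trien-12,6-olide
Conditions: HF·pyridine, pyridine/THF, 0 °C to rt
Reagents that add atoms: none
Why: Buffered fluoride desilylation frees the C8 alcohol without base, so the acetate, the butenolide γ-hydrogen and the skipped enone are not disturbed.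

**Step 16**
Reactants: 21 (6R,8S)-13-acetoxy-8-hydroxy-2-oxogermacra-1(10)E,4E,7(11)-trien-12,6-olide
Product: 22 (6R,8S)-13-acetoxy-8-(methacryloyloxy)-2-oxogermacra-1(10)E,4E,7(11)-trien-12,6-olide (CNP0325594.1)
Conditions: methacrylic anhydride (1.5 equiv), DMAP (0.2 equiv), pyridine, CH2Cl2, 0 °C to rt
Reagents that add atoms: methacrylic anhydride C=C(C)C(=O)OC(=O)C(C)=C
Why: DMAP-catalysed acylation of the secondary alcohol occurs at oxygen with retention at C8 and should give the target.

**Compound list**
1 | 3-(trimethylsilyl)prop-2-ynal | C[Si](C)(C)C#CC=O | starting material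
2 | allenylboronic acid pinacol ester | C=C=CB1OC(C)(C)C(C)(C)O1 | starting material
3 | (S)-1-(trimethylsilyl)hexa-1,5-diyn-3-ol | C#CC[C@H](O)C#C[Si](C)(C)C | intermediate
4 | (S)-3-(tert-butyldimethylsilyloxy)-1-(trimethylsilyl)hexa-1,5-diyne | C#CC[C@H](O[Si](C)(C)C(C)(C)C)C#C[Si](C)(C)C | intermediate
5 | (S,E)-3-(tert-butyldimethylsilyloxy)-6-iodo-5-methyl-1-(trimethylsilyl)hex-5-en-1-yne | I/C=C(C)/C[C@H](O[Si](C)(C)C(C)(C)C)C#C[Si](C)(C)C | intermediate
6 | (S,E)-3-(tert-butyldimethylsilyloxy)-6-iodo-5-methylhex-5-en-1-yne | I/C=C(C)/C[C@H](O[Si](C)(C)C(C)(C)C)C#C | intermediate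
7 | S-ethyl (S,E)-4-(tert-butyldimethylsilyloxy)-7-iodo-6-methylhept-6-en-2-ynethioate | CCSC(=O)C#C[C@@H](O[Si](C)(C)C(C)(C)C)C/C(C)=C/I | intermediate
8 | 4-methylpyridine | Cc1ccncc1 | starting material
9 | 4-methylpyridinium-1-sulfonate | Cc1cc[n+](S(=O)(=O)[O-])cc1 | intermediate
10 | potassium (1E,3E)-3-methyl-5-oxopenta-1,3-dien-1-olate | O=C/C=C(C)/C=C/[O-].[K+] | intermediate
11 | (1E,3E)-3-methyl-5-oxopenta-1,3-dien-1-yl methyl carbonate | O=C/C=C(C)/C=C/OC(=O)OC | intermediate
12 | S-ethyl (4S,6E,9E,11E)-4-(tert-butyldimethylsilyloxy)-8-hydroxy-12-(methoxycarbonyloxy)-6,10-dimethyldodeca-6,9,11-trien-2-ynethioate (carbinol epimers) | CCSC(=O)C#C[C@@H](O[Si](C)(C)C(C)(C)C)C/C(C)=C/C(O)/C=C(C)/C=C/OC(=O)OC | intermediate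
13 | S-ethyl (4S,6E,9E,11E)-4-(tert-butyldimethylsilyloxy)-12-(methoxycarbonyloxy)-6,10-dimethyl-8-oxododeca-6,9,11-trien-2-ynethioate | CCSC(=O)C#C[C@@H](O[Si](C)(C)C(C)(C)C)C/C(C)=C/C(=O)/C=C(C)/C=C/OC(=O)OC | intermediate
14 | samarium dienolate radical (O2-bound trivalent samarium, spin at C6) | CCSC(=O)C#C[C@@H](O[Si](C)(C)C(C)(C)C)C/C(C)=C/C(O[Sm](I)I)=CC(C)=C[CH]OC(=O)OC | intermediate
15 | cyclised samarium dienolate–allenolate (ten-membered ring closed, carbonate still on O6) | CC(C)(C)[Si](C)(C)O[C@H]1C/C(C)=C/C(O[Sm](I)I)=CC(C)=C[C@@H](OC(=O)OC)C1=C=C(O[Sm](I)I)SCC | intermediate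
16 | lactone samarium dienolate (butenolide closed, C2 still enolate) | CC(C)(C)[Si](C)(C)O[C@H]1C/C(C)=C/C(O[Sm](I)I)=CC(C)=C[C@H]2OC(=O)C(C(=O)SCC)=C12 | intermediate
17 | S-ethyl (6R,8S)-8-(tert-butyldimethylsilyloxy)-2-oxogermacra-1(10)E,4E,7(11)-trien-12,6-olide-13-thioate | CC(C)(C)[Si](C)(C)O[C@H]1C/C(C)=C/C(=O)C/C(C)=C/[C@H]2OC(=O)C(C(=O)SCC)=C12 | intermediate
18 | (6R,8S)-8-(tert-butyldimethylsilyloxy)-2,13-dioxogermacra-1(10)E,4E,7(11)-trien-12,6-olide | CC(C)(C)[Si](C)(C)O[C@H]1C/C(C)=C/C(=O)C/C(C)=C/[C@H]2OC(=O)C(C=O)=C12 | intermediate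
19 | (6R,8S)-8-(tert-butyldimethylsilyloxy)-13-hydroxy-2-oxogermacra-1(10)E,4E,7(11)-trien-12,6-olide | CC(C)(C)[Si](C)(C)O[C@H]1C/C(C)=C/C(=O)C/C(C)=C/[C@H]2OC(=O)C(CO)=C12 | intermediate
20 | (6R,8S)-13-acetoxy-8-(tert-butyldimethylsilyloxy)-2-oxogermacra-1(10)E,4E,7(11)-trien-12,6-olide | CC(C)(C)[Si](C)(C)O[C@H]1C/C(C)=C/C(=O)C/C(C)=C/[C@H]2OC(=O)C(COC(C)=O)=C12 | intermediate
21 | (6R,8S)-13-acetoxy-8-hydroxy-2-oxogermacra-1(10)E,4E,7(11)-trien-12,6-olide | O[C@H]1C/C(C)=C/C(=O)C/C(C)=C/[C@H]2OC(=O)C(COC(C)=O)=C12 | intermediate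
22 | (6R,8S)-13-acetoxy-8-(methacryloyloxy)-2-oxogermacra-1(10)E,4E,7(11)-trien-12,6-olide | C=C(C)C(=O)O[C@H]1C/C(C)=C/C(=O)C/C(C)=C/[C@H]2OC(=O)C(COC(C)=O)=C12 | target

**Count**
Total steps: 16. Longest linear sequence: 13 (steps 1–5 and 9–16).

**Steps most likely to fail**

1. Step 11 (proposed new method). What may go wrong: intermolecular reductive dimerisation or simple conjugate reduction before ring closure; coupling through C4 instead of C6; poor facial selectivity at C6; loss of the C1=C10 geometry while the enone is a radical anion; expulsion of the C6 oxygen from the dienolate; further reduction of the electron-poor product. Fallback with known chemistry, setting out from 13 and returning at 19: β-iodo Baylis–Hillman-type iodo-hydroxymethylation of the alkynyl thioester (Et2AlI, then monomeric formaldehyde, CH2Cl2, −78 °C) should give the (Z)-β-iodo-α-(hydroxymethyl) enethioate F1. Mild methanolysis of the enol carbonate (K2CO3 cat., MeOH, −20 °C) unmasks the C6 enal and gives the keto aldehyde F2. An intramolecular Nozaki–Hiyama–Kishi reaction (CrCl2, NiCl2 cat., DMF/THF, high dilution) then forms C6–C7, and the chromium alkoxide lactonises onto the cis thioester to give 19. In this variant the lactone carbonyl comes from the thioester carbon and C13 from formaldehyde.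

2. Step 12. What may go wrong: conjugate reduction of the doubly activated C7=C11 alkene by the silane, palladium-hydride isomerisation of the skipped C4=C5 alkene into conjugation, or over-reduction of the aldehyde. Fallback, setting out from 17 and returning at 19: silver-assisted hydrolysis of the thioester (AgNO3, 2,6-lutidine, aq. THF) gives the carboxylic acid F3. Activation as the isobutyl carbonic anhydride F4 (isobutyl chloroformate, N-methylmorpholine, THF, −20 °C) and reduction with NaBH4 at −40 °C gives 19 without passing through aldehyde 18.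

3. Step 1. What may go wrong: weak enantiofacial discrimination because an ynal lies outside the usual aldehyde scope of the catalyst, and an uncatalysed background allenylboration; both would erode the only reagent-controlled centre. Fallback, setting out from 1 and returning at 3: zinc-mediated Barbier propargylation (propargyl bromide, Zn, THF/aq. NH4Cl) gives the racemic alcohol F5. Oxidation (MnO2, CH2Cl2) gives the ynone F6. Noyori transfer hydrogenation with RuCl[(S,S)-TsDPEN](p-cymene) in iPrOH, which is reliable for alkynyl ketones, should then deliver (S)-3.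

**Further compounds**
F1 | step 11 | S-ethyl (2Z,4S,6E,9E,11E)-4-(tert-butyldimethylsilyloxy)-2-(hydroxymethyl)-3-iodo-12-(methoxycarbonyloxy)-6,10-dimethyl-8-oxododeca-2,6,9,11-tetraenethioate | CCSC(=O)/C(CO)=C(\I)[C@@H](O[Si](C)(C)C(C)(C)C)C/C(C)=C/C(=O)/C=C(C)/C=C/OC(=O)OC
F2 | step 11 | S-ethyl (2Z,4S,6E,10E)-4-(tert-butyldimethylsilyloxy)-2-(hydroxymethyl)-3-iodo-6,10-dimethyl-8,12-dioxododeca-2,6,10-trienethioate | CCSC(=O)/C(CO)=C(\I)[C@@H](O[Si](C)(C)C(C)(C)C)C/C(C)=C/C(=O)C/C(C)=C/C=O
F3 | step 12 | (6R,8S)-8-(tert-butyldimethylsilyloxy)-2-oxogermacra-1(10)E,4E,7(11)-trien-12,6-olide-13-oic acid | CC(C)(C)[Si](C)(C)O[C@H]1C/C(C)=C/C(=O)C/C(C)=C/[C@H]2OC(=O)C(C(=O)O)=C12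
F4 | step 12 | isobutyl carbonic anhydride of acid F3 | CC(C)(C)[Si](C)(C)O[C@H]1C/C(C)=C/C(=O)C/C(C)=C/[C@H]2OC(=O)C(C(=O)OC(=O)OCC(C)C)=C12
F5 | step 1 | racemic 1-(trimethylsilyl)hexa-1,5-diyn-3-ol | C#CCC(O)C#C[Si](C)(C)C
F6 | step 1 | 1-(trimethylsilyl)hexa-1,5-diyn-3-one | C#CCC(=O)C#C[Si](C)(C)C
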